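The carbocycle of the chromane core (C4a, C5, C6, C7, C8, C8a) is a masked phloroglucinol: C6–C7(=O)–C8 is a ketone flanked by its two α-carbons, and C5–C4a=C8a(–O1) is a β-oxyacrylate embedded in the dihydropyranone ring. The key step is a one-pot anionic [3+3] benzannulation: a regiodefined enolate, released from an enol lactone, adds to a 6-methylthio-dihydropyranone ester with loss of thiolate (C8–C8a), and Dieckmann closure (C5–C6) then delivers the complete 5,7-dihydroxychromanone acid. A Pd-catalysed asymmetric dearomative prenylation finally creates the quaternary C6.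

Key step: step 13

Remark: the target is taken as the 4-enol/5,7-dione tautomer drawn in its SMILES. Acid 24 may close reversibly onto its 7-OH (dihydrocoumarin form), and the aqueous carbonate of step 14 keeps it open.
Remark: in steps 5 and 14 the catalyst antipode is chosen for the product configuration required; for step 14 it is fixed in a first screen, and if a first run of step 5 shows the opposite sense, (DHQ)2AQN is used instead, with no change to the route.

Step 1
Reactants: 1 (1S,5S)-(−)-α-pinene
Product: 2 2-[(1R,3R)-3-acetyl-2,2-dimethylcyclobutyl]acetic acid (cis-pinonic acid)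
Conditions: RuCl3·xH2O (2 mol %), NaIO4 (4 equiv), MeCN/EtOAc/H2O, rt
Reagents that add atoms: sodium periodate, [Na+].[O-]I(=O)(=O)=O
Why: RuO4-catalysed oxidative cleavage of the trisubstituted alkene should give the keto acid, with both ring stereocentres of the pinene carried over untouched (cis-1,3).

Step 2
Reactants: 2 cis-pinonic acid
Product: 3 2-[(1R,3S)-2,2-dimethyl-3-(prop-1-en-2-yl)cyclobutyl]acetic acid
Conditions: Ph3PCH3Br (1.5 equiv), KOt-Bu (2.6 equiv), THF, 0 °C → rt; then 1 M HCl
Reagents that add atoms: methyltriphenylphosphonium bromide, C[P+](c1ccccc1)(c1ccccc1)c1ccccc1.[Br-]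
Why: Wittig methylenation of the methyl ketone on the potassium carboxylate should install the isopropenyl group; the ylide is kept cold and in small excess to limit epimerisation α to the ketone.

Step 3
Reactants: 3 isopropenyl acid
Product: 4 2-[(1R,3S)-2,2-dimethyl-3-(prop-1-en-2-yl)cyclobutyl]ethan-1-ol
Conditions: LiAlH4, THF, 0 °C → rt
Reagents that add atoms: none
Why: Hydride reduction of the carboxylic acid to the primary alcohol leaves the 1,1-disubstituted alkene and both stereocentres untouched.

Step 4
Reactants: 4 cyclobutylethanol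
Product: 5 (1R,3S)-1-(2-iodoethyl)-2,2-dimethyl-3-(prop-1-en-2-yl)cyclobutane
Conditions: I2, PPh3, imidazole, CH2Cl2, 0 °C → rt
Reagents that add atoms: iodine, II
Why: Appel iodination of the unhindered primary alcohol gives the alkyl iodide needed for zinc insertion.

Step 5
Reactants: 6 3-phenylglutaric anhydride
Product: 7 (3S)-5-methoxy-5-oxo-3-phenylpentanoic acid
Conditions: MeOH (10 equiv), (DHQD)2AQN (20 mol %), Et2O, −30 °C
Reagents that add atoms: methanol, CO
Why: Cinchona-alkaloid-catalysed desymmetrising methanolysis of the prochiral anhydride differentiates the enantiotopic carbonyls by general-base catalysis and sets the benzylic stereocentre (S) under catalyst control.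

Step 6
Reactants: 7 (S)-hemiester, 5 alkyl iodide
Product: 10 methyl (3S)-7-[(1S,3S)-2,2-dimethyl-3-(prop-1-en-2-yl)cyclobutyl]-5-oxo-3-phenylheptanoate, via acid chloride 8 (not isolated), via alkylzinc iodide 9 (not isolated)
Conditions: 7, (COCl)2, cat. DMF, CH2Cl2, 0 °C → rt, evaporate; 5, Zn dust, LiCl, THF, 40 °C; combine, Pd(PPh3)4 (5 mol %), THF, 0 °C → rt
Reagents that add atoms: none
Why: Negishi acylation of the primary alkylzinc with the acid chloride should give the ketone chemoselectively beside the methyl ester, and the stereocentre β to the acyl group cannot enolise.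

Step 7
Reactants: 10 keto ester
Product: 11 (3S)-7-[(1S,3S)-2,2-dimethyl-3-(prop-1-en-2-yl)cyclobutyl]-5-oxo-3-phenylheptanoic acid
Conditions: LiOH·H2O, THF/H2O (3:1), 0 °C → rt; then 1 M HCl
Reagents that add atoms: lithium hydroxide, [Li+].[OH-]
Why: Saponification of the unhindered methyl ester in water is faster than any Dieckmann closure of the δ-keto ester and leaves the β-stereocentre untouched.

Step 8
Reactants: 11 δ-keto acid
Product: 12 (4R)-6-{2-[(1S,3S)-2,2-dimethyl-3-(prop-1-en-2-yl)cyclobutyl]ethyl}-4-phenyl-3,4-dihydro-2H-pyran-2-one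
Conditions: Ac2O, NaOAc, 100 °C
Reagents that add atoms: none
Why: Enol lactonisation through the mixed anhydride should give the more stable endocyclic enol ester, a temporary ring that masks the acid and stores the ketone as its enol toward the benzylic side (the future C8).

Step 9
Reactants: 13 (4S)-4-benzyl-3-propanoyl-1,3-oxazolidin-2-one, 14 acetaldehyde
Product: 15 (4S)-4-benzyl-3-[(2S,3R)-3-hydroxy-2-methylbutanoyl]-1,3-oxazolidin-2-one
Conditions: Bu2BOTf, i-Pr2NEt, CH2Cl2, −78 → 0 °C; MeCHO, −78 → 0 °C; pH 7 buffer, MeOH, H2O2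
Reagents that add atoms: none
Why: Evans syn-aldol reaction: the Z-boron enolate reacts through a Zimmerman–Traxler chair on the face dictated by the auxiliary, setting both stereocentres (2S,3R) of the future C3/C2 of the chromanone.

Step 10
Reactants: 15 aldol adduct
Product: 16 (2S,3R)-3-hydroxy-N-methoxy-N,2-dimethylbutanamide
Conditions: MeNHOMe·HCl, AlMe3, CH2Cl2, −15 → 0 °C
Reagents that add atoms: N,O-dimethylhydroxylamine hydrochloride, CNOC.Cl
Why: Aluminium-amide transamidation, assisted by the free β-hydroxyl, exchanges the auxiliary for the Weinreb amide without epimerisation.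

Step 11
Reactants: 16 Weinreb amide, 17 methyl acetate
Product: 18 methyl (4S,5R)-5-hydroxy-4-methyl-3-oxohexanoate
Conditions: LDA (4.2 equiv), MeOAc (4.0 equiv), THF, −78 °C; 16, −78 → −40 °C; AcOH quench at −78 °C
Reagents that add atoms: none
Why: Claisen-type acylation of the ester enolate by the Weinreb amide stops at the chelated tetrahedral intermediate, and excess enolate absorbs the hydroxyl proton so that the δ-hydroxy-β-keto ester is obtained.

Step 12
Reactants: 18 δ-hydroxy-β-keto ester
Product: 20 methyl (2R,3S)-2,3-dimethyl-6-(methylsulfanyl)-4-oxo-3,4-dihydro-2H-pyran-5-carboxylate, via ketene dithioacetal 19 (not isolated)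
Conditions: K2CO3 (3 equiv), CS2 (1.2 equiv), DMF, 0 °C; MeI (2.1 equiv), 0 °C → rt; then 45 °C
Reagents that add atoms: carbon disulfide, S=C=S; iodomethane, CI
Why: Dithiocarboxylation and double S-methylation give the α-oxo ketene dithioacetal, whose free hydroxyl should then close 6-endo onto the push–pull carbon with loss of methanethiolate (intramolecular vinylic substitution), with retention at both stereocentres.

Step 13
Reactants: 12 enol lactone, 20 methylthio-pyranone ester
Product: 24 (3S)-3-[(2R,3S)-6-{[(1R,3S)-2,2-dimethyl-3-(prop-1-en-2-yl)cyclobutyl]methyl}-5,7-dihydroxy-2,3-dimethyl-4-oxo-3,4-dihydro-2H-chromen-8-yl]-3-phenylpropanoic acid, via silyl enol ether carboxylate 21 (not isolated), via dipotassium enolate carboxylate 22 (not isolated), via coupled pyranone keto acid 23 (not isolated)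
Conditions: KOSiMe3 (1.05 equiv), THF, 0 °C; KOt-Bu (1.0 equiv), −78 °C; 20, −78 → −40 °C; LDA (2.6 equiv), −78 → 0 °C; 1 M HCl to pH 3, 0 °C
Reagents that add atoms: potassium trimethylsilanolate, C[Si](C)(C)[O-].[K+]
Why: Silanolate opens the enol lactone at the acyl carbon, the silyl group passes to the enolate oxygen and tert-butoxide removes it again, so that 22 carries its nucleophilic carbon only on the benzylic side of the ketone; this carbon adds to the methylthio-bearing carbon of 20 with expulsion of thiolate (C8–C8a), then LDA forms the α′-carbanion on the other side of the ketone, which attacks the ring ester (C5–C6), methoxide leaves and the 1,3-dione enolises to the phenol. The closest known reaction type is the Michael (addition–elimination)/Claisen [3+3] benzannulation of ketone enolates with α-oxo ketene dithioacetals and alkoxymethylene malonates. The carbocycle closes by a 6-(enolendo)-exo-trig Dieckmann acylation, the pyranone ring being already present. No new stereocentre survives, since the transient sp3 centre at C8 is lost on enolisation and aromatisation, and the four existing centres lie outside the reacting array. The step needs regioselectivity (which α-carbon bonds to C8a), secured by the enol lactone that stores the enol double bond toward C8, and C- over O-acylation, which should follow because the α′-carbanion is the most nucleophilic site of the polyanion and is generated at −78 °C before the enolate oxygen can lactonise onto the ester. The carboxylate form of the side chain keeps its α-CH2 non-acidic, so LDA should deprotonate only the ketone α′-position, and the low temperature limits enolisation at C3 of the cis-2,3-dimethylpyranone.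

Step 14
Reactants: 24 chromanone acid, 25 3-methylbut-2-en-1-yl acetate (prenyl acetate)
Product: 26 (3S)-3-[(2R,3S,6R)-6-{[(1R,3S)-2,2-dimethyl-3-(prop-1-en-2-yl)cyclobutyl]methyl}-4-hydroxy-2,3-dimethyl-6-(3-methylbut-2-en-1-yl)-5,7-dioxo-3,5,6,7-tetrahydro-2H-chromen-8-yl]-3-phenylpropanoic acid (target)
Conditions: Pd2(dba)3·CHCl3 (2.5 mol %), DACH-phenyl Trost ligand (7.5 mol %, antipode chosen for (6R)-26), Cs2CO3 (2.2 equiv), THF/H2O (20:1), 0 °C → rt; pH 4 buffer
Reagents that add atoms: none
Why: Tsuji–Trost allylic dearomatisation: the 7-phenoxide should attack the primary terminus of the π-prenyl–Pd complex through C6 (flanked by both oxygens and less hindered than C8), and the chiral pocket of the ligand selects the face, setting the quaternary (6R) centre under catalyst control.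

Compound list
1 | (1S,5S)-(−)-α-pinene | CC1=CC[C@H]2C[C@@H]1C2(C)C | starting material
2 | 2-[(1R,3R)-3-acetyl-2,2-dimethylcyclobutyl]acetic acid | CC(=O)[C@@H]1C[C@H](CC(=O)O)C1(C)C | intermediate
3 | 2-[(1R,3S)-2,2-dimethyl-3-(prop-1-en-2-yl)cyclobutyl]acetic acid | C=C(C)[C@@H]1C[C@H](CC(=O)O)C1(C)C | intermediate
4 | 2-[(1R,3S)-2,2-dimethyl-3-(prop-1-en-2-yl)cyclobutyl]ethan-1-ol | C=C(C)[C@@H]1C[C@H](CCO)C1(C)C | intermediate
5 | (1R,3S)-1-(2-iodoethyl)-2,2-dimethyl-3-(prop-1-en-2-yl)cyclobutane | C=C(C)[C@@H]1C[C@H](CCI)C1(C)C | intermediate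
6 | 3-phenylglutaric anhydride (4-phenyloxane-2,6-dione) | O=C1CC(c2ccccc2)CC(=O)O1 | starting material
7 | (3S)-5-methoxy-5-oxo-3-phenylpentanoic acid | OC(=O)C[C@@H](CC(=O)OC)c1ccccc1 | intermediate
8 | methyl (3R)-5-chloro-5-oxo-3-phenylpentanoate (not isolated) | ClC(=O)C[C@@H](CC(=O)OC)c1ccccc1 | intermediate
9 | {2-[(1R,3S)-2,2-dimethyl-3-(prop-1-en-2-yl)cyclobutyl]ethyl}zinc iodide (not isolated) | C=C(C)[C@@H]1C[C@H](CC[Zn]I)C1(C)C | intermediate
10 | methyl (3S)-7-[(1S,3S)-2,2-dimethyl-3-(prop-1-en-2-yl)cyclobutyl]-5-oxo-3-phenylheptanoate | C=C(C)[C@@H]1C[C@H](CCC(=O)C[C@@H](CC(=O)OC)c2ccccc2)C1(C)C | intermediate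
11 | (3S)-7-[(1S,3S)-2,2-dimethyl-3-(prop-1-en-2-yl)cyclobutyl]-5-oxo-3-phenylheptanoic acid | C=C(C)[C@@H]1C[C@H](CCC(=O)C[C@@H](CC(=O)O)c2ccccc2)C1(C)C | intermediate
12 | (4R)-6-{2-[(1S,3S)-2,2-dimethyl-3-(prop-1-en-2-yl)cyclobutyl]ethyl}-4-phenyl-3,4-dihydro-2H-pyran-2-one | C=C(C)[C@@H]1C[C@H](CCC2=C[C@H](c3ccccc3)CC(=O)O2)C1(C)C | intermediate
13 | (4S)-4-benzyl-3-propanoyl-1,3-oxazolidin-2-one | CCC(=O)N1[C@@H](Cc2ccccc2)COC1=O | starting material
14 | acetaldehyde | CC=O | starting material
15 | (4S)-4-benzyl-3-[(2S,3R)-3-hydroxy-2-methylbutanoyl]-1,3-oxazolidin-2-one | C[C@@H](O)[C@H](C)C(=O)N1[C@@H](Cc2ccccc2)COC1=O | intermediate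
16 | (2S,3R)-3-hydroxy-N-methoxy-N,2-dimethylbutanamide | C[C@@H](O)[C@H](C)C(=O)N(C)OC | intermediate
17 | methyl acetate | COC(C)=O | starting material
18 | methyl (4S,5R)-5-hydroxy-4-methyl-3-oxohexanoate | C[C@@H](O)[C@H](C)C(=O)CC(=O)OC | intermediate
19 | methyl (4S,5R)-2-[bis(methylsulfanyl)methylidene]-5-hydroxy-4-methyl-3-oxohexanoate (not isolated) | C[C@@H](O)[C@H](C)C(=O)C(C(=O)OC)=C(SC)SC | intermediate
20 | methyl (2R,3S)-2,3-dimethyl-6-(methylsulfanyl)-4-oxo-3,4-dihydro-2H-pyran-5-carboxylate | COC(=O)C1=C(SC)O[C@H](C)[C@H](C)C1=O | intermediate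
21 | potassium (3R,4Z)-7-[(1S,3S)-2,2-dimethyl-3-(prop-1-en-2-yl)cyclobutyl]-3-phenyl-5-(trimethylsilyloxy)hept-4-enoate (not isolated) | C=C(C)[C@@H]1C[C@H](CC/C(O[Si](C)(C)C)=C/[C@@H](CC(=O)[O-])c2ccccc2)C1(C)C.[K+] | intermediate
22 | dipotassium (3R,4Z)-7-[(1S,3S)-2,2-dimethyl-3-(prop-1-en-2-yl)cyclobutyl]-5-oxido-3-phenylhept-4-enoate (not isolated) | C=C(C)[C@@H]1C[C@H](CC/C([O-])=C/[C@@H](CC(=O)[O-])c2ccccc2)C1(C)C.[K+].[K+] | intermediate
23 | (3R)-7-[(1S,3S)-2,2-dimethyl-3-(prop-1-en-2-yl)cyclobutyl]-4-[(2R,3S)-5-(methoxycarbonyl)-2,3-dimethyl-4-oxo-3,4-dihydro-2H-pyran-6-yl]-5-oxo-3-phenylheptanoic acid (both C4 epimers; present as its salt; not isolated) | C=C(C)[C@@H]1C[C@H](CCC(=O)C([C@@H](CC(=O)O)c2ccccc2)C2=C(C(=O)OC)C(=O)[C@@H](C)[C@@H](C)O2)C1(C)C | intermediate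
24 | (3S)-3-[(2R,3S)-6-{[(1R,3S)-2,2-dimethyl-3-(prop-1-en-2-yl)cyclobutyl]methyl}-5,7-dihydroxy-2,3-dimethyl-4-oxo-3,4-dihydro-2H-chromen-8-yl]-3-phenylpropanoic acid | C=C(C)[C@@H]1C[C@H](Cc2c(O)c3C(=O)[C@@H](C)[C@@H](C)Oc3c([C@@H](CC(=O)O)c3ccccc3)c2O)C1(C)C | intermediate
25 | 3-methylbut-2-en-1-yl acetate | CC(=O)OCC=C(C)C | starting material
26 | (3S)-3-[(2R,3S,6R)-6-{[(1R,3S)-2,2-dimethyl-3-(prop-1-en-2-yl)cyclobutyl]methyl}-4-hydroxy-2,3-dimethyl-6-(3-methylbut-2-en-1-yl)-5,7-dioxo-3,5,6,7-tetrahydro-2H-chromen-8-yl]-3-phenylpropanoic acid | C=C(C)[C@@H]1C[C@H](C[C@@]2(CC=C(C)C)C(=O)C3=C(O)[C@@H](C)[C@@H](C)OC3=C([C@@H](CC(=O)O)c3ccccc3)C2=O)C1(C)C | target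

Total step count: 14. Longest linear sequence: 9 steps (1, 2, 3, 4, 6, 7, 8, 13, 14).

Steps most likely to fail

Step 13. Three processes may interfere. The enolate oxygen of the coupled anion may lactonise onto the ring ester (fused 2-pyranone) before the α′-carbanion is formed. The enolate may take the C3 proton of 20 instead of adding, which would erode the cis-2,3-dimethyl relationship. The second deprotonation may be slow. The fallback accepts the lactonisation instead of fighting it. It sets out from 12 and 20: the same enolate (KOSiMe3, then KOt-Bu) is combined with 20 and the mixture is warmed to rt without amide base, so that addition–elimination and O-acylation should give (3S)-3-[(2R,3S)-7-{2-[(1S,3S)-2,2-dimethyl-3-(prop-1-en-2-yl)cyclobutyl]ethyl}-2,3-dimethyl-4,5-dioxo-3,4-dihydro-2H,5H-pyrano[4,3-b]pyran-8-yl]-3-phenylpropanoic acid F1, isolated after acidification. Heating F1 with Mg(OMe)2 in MeOH (60 °C) should reopen the pyranone by methoxide to the magnesium-chelated keto ester, and Claisen closure through carbon then gives the phloroglucinol; the fallback comes back to the route at 24.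

Step 14. The catalyst may discriminate the faces of the phenoxide poorly. Attack may also occur at the tertiary allyl terminus (reverse prenyl), at C8 or on oxygen, and the C-allylation may be reversible. The fallback installs the smaller allyl group, for which asymmetric allylic dearomatisation is best precedented, and builds the prenyl group afterwards. It sets out from 24: allyl methyl carbonate with Pd2(dba)3 and the same ligand, whose antipode is again selected for the (6R) centre, should give (3S)-3-[(2R,3S,6R)-6-{[(1R,3S)-2,2-dimethyl-3-(prop-1-en-2-yl)cyclobutyl]methyl}-4-hydroxy-2,3-dimethyl-5,7-dioxo-6-(prop-2-en-1-yl)-3,5,6,7-tetrahydro-2H-chromen-8-yl]-3-phenylpropanoic acid F2. Cross-metathesis of F2 with 2-methylbut-2-ene (Grubbs second-generation catalyst, CH2Cl2, 40 °C) should convert the monosubstituted alkene into the prenyl group while the 1,1-disubstituted isopropenyl group stays inert; the fallback comes back to the route at 26.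

Step 12. The free hydroxyl may lactonise onto the methyl ester instead of closing onto the dithioacetal carbon, and the β-hydroxy ketone may undergo retro-aldol cleavage or dehydration under carbonate. The fallback protects the alcohol through the sequence. It sets out from 16: Et3SiCl and imidazole give (2S,3R)-N-methoxy-N,2-dimethyl-3-(triethylsilyloxy)butanamide F3. Acylation of lithiated methyl acetate by F3 gives methyl (4S,5R)-4-methyl-3-oxo-5-(triethylsilyloxy)hexanoate F4. K2CO3, CS2 and MeI give methyl (4S,5R)-2-[bis(methylsulfanyl)methylidene]-4-methyl-3-oxo-5-(triethylsilyloxy)hexanoate F5. HF·pyridine in MeCN removes the silyl group under acidic conditions that activate the dithioacetal carbon, and the liberated alcohol should close the ring; the fallback comes back to the route at 20.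

Further compounds
F1 | step 13 | (3S)-3-[(2R,3S)-7-{2-[(1S,3S)-2,2-dimethyl-3-(prop-1-en-2-yl)cyclobutyl]ethyl}-2,3-dimethyl-4,5-dioxo-3,4-dihydro-2H,5H-pyrano[4,3-b]pyran-8-yl]-3-phenylpropanoic acid | C=C(C)[C@@H]1C[C@H](CCC2=C([C@@H](CC(=O)O)c3ccccc3)C3=C(C(=O)O2)C(=O)[C@@H](C)[C@@H](C)O3)C1(C)C
F2 | step 14 | (3S)-3-[(2R,3S,6R)-6-{[(1R,3S)-2,2-dimethyl-3-(prop-1-en-2-yl)cyclobutyl]methyl}-4-hydroxy-2,3-dimethyl-5,7-dioxo-6-(prop-2-en-1-yl)-3,5,6,7-tetrahydro-2H-chromen-8-yl]-3-phenylpropanoic acid | C=C(C)[C@@H]1C[C@H](C[C@@]2(CC=C)C(=O)C3=C(O)[C@@H](C)[C@@H](C)OC3=C([C@@H](CC(=O)O)c3ccccc3)C2=O)C1(C)C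
F3 | step 12 | (2S,3R)-N-methoxy-N,2-dimethyl-3-(triethylsilyloxy)butanamide | CC[Si](CC)(CC)O[C@H](C)[C@H](C)C(=O)N(C)OC
F4 | step 12 | methyl (4S,5R)-4-methyl-3-oxo-5-(triethylsilyloxy)hexanoate | CC[Si](CC)(CC)O[C@H](C)[C@H](C)C(=O)CC(=O)OC
F5 | step 12 | methyl (4S,5R)-2-[bis(methylsulfanyl)methylidene]-4-methyl-3-oxo-5-(triethylsilyloxy)hexanoate | CC[Si](CC)(CC)O[C@H](C)[C@H](C)C(=O)C(C(=O)OC)=C(SC)SC
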